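**Retrosynthetic overview**
- Ring: the benzene ring is bought with creosol 1. No ring is formed at any stage.
- Three C–Br bonds: 1 is brominated at all three free ring positions to give tribromocreosol 2.
- Key bond, benzylic C–O: 2 is oxidised at the phenol to para-quinone methide 3, rested as benzylic trifluoroacetate 4, and hydrated to target 5 (disconnection CH2–OH).

Assumption: the target has no stereocentre and is achiral, so no stereocontrol is needed anywhere.
Assumption: the route has two steps in all, so the closing risk section treats both of them; there is no third step to rank.

**Step 1**
Reactants: 1 creosol (2-methoxy-4-methylphenol)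
Product: 2 3,5,6-tribromo-2-methoxy-4-methylphenol (tribromocreosol; the same compound as 2,3,5-tribromo-6-methoxy-4-methylphenol)
Conditions: Br2 (3.1 equiv), AcOH, 15 → 45 °C, dark; then H2O, filter
Reagents that add atoms: bromine, BrBr
Why: Electrophilic aromatic bromination; OH (ortho, C6), OMe (para C5, ortho C3) and CH3 together activate exactly the three free ring positions, and holding bromine near three equivalents stops before ipso attack at the methyl-bearing carbon; no stereocentre is formed.

**Step 2**
Reactants: 2 3,5,6-tribromo-2-methoxy-4-methylphenol
Product: 5 (2,3,6-tribromo-4-hydroxy-5-methoxyphenyl)methanol, via para-quinone methide 3 (not isolated), via benzylic trifluoroacetate 4 (not isolated)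
Conditions: PhI(OCOCF3)2 (1.05 equiv, added over 30 min), CH2Cl2/CF3CO2H (10:1), 4 Å molecular sieves, −20 → 0 °C; then acetone/H2O (3:1), 0 °C → rt
Reagents that add atoms: water, O; [bis(trifluoroacetoxy)iodo]benzene, FC(F)(F)C(=O)OI(OC(=O)C(F)(F)F)c1ccccc1 (gives the CF3CO2 group of 4 only; no atom of it stays in 5)
Why: Proposed new method: an ipso-reversible oxidative benzylic C–H oxygenation of a fully ring-substituted para-cresol, not yet shown for a polybrominated, non-tert-butylated cresol stopped at the alcohol; ligand exchange of the phenol on the trivalent-iodine reagent and loss of PhI gives an ortho-methoxy-stabilised phenoxenium ion with every ring position blocked, and because the only nucleophile present is the weakly nucleophilic, highly nucleofugal trifluoroacetate, any dearomatised ipso adduct re-ionises, so the cation drains by loss of a proton from the para-methyl group to quinone methide 3, which rests as the aromatic trifluoroacetate 4; 4 is a markedly electron-poorer phenol than 2, so the single equivalent of oxidant is consumed by 2 alone, and water is admitted only after the oxidant is spent, so that 1,6-hydration of 3 forms the benzylic C–O bond without over-oxidation to the aldehyde and without water-induced ortho-quinone formation at the guaiacol unit; the closest known reaction types are the hypervalent-iodine oxidative dearomatisation of para-alkylphenols to para-quinol derivatives and the Zincke conversion of polybromo-para-cresols by bromine into 4-hydroxybenzyl bromides through quinone methides.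

**Compound list**
1 | creosol (2-methoxy-4-methylphenol) | COc1cc(C)ccc1O | starting material
2 | 3,5,6-tribromo-2-methoxy-4-methylphenol | COc1c(O)c(Br)c(Br)c(C)c1Br | intermediate
3 | 2,3,5-tribromo-6-methoxy-4-methylidenecyclohexa-2,5-dien-1-one (para-quinone methide) | C=C1C(Br)=C(Br)C(=O)C(OC)=C1Br | intermediate
4 | (2,3,6-tribromo-4-hydroxy-5-methoxyphenyl)methyl trifluoroacetate | COc1c(O)c(Br)c(Br)c(COC(=O)C(F)(F)F)c1Br | intermediate
5 | (2,3,6-tribromo-4-hydroxy-5-methoxyphenyl)methanol | COc1c(O)c(Br)c(Br)c(CO)c1Br | target

**Totals**
Total step count: 2. Longest linear sequence: 2.

**Steps most likely to fail (both steps of the route, most risky first)**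

Step 2 (the proposed new step). The risks are three:
- an ipso trifluoroacetate adduct that does not re-ionise;
- loss of the O-methyl group to an ortho-quinone;
- oligomeric benzyl aryl ethers when 3 meets phenol instead of water.

The fallback uses known chemistry, sets out from 2 and comes back at 5. It abandons phenol oxidation for radical functionalisation of the methyl group on a masked phenol. Acetylation of 2 (Ac2O, pyridine, catalytic 4-(dimethylamino)pyridine, CH2Cl2, rt) gives 2,3,5-tribromo-6-methoxy-4-methylphenyl acetate F2. Wohl–Ziegler bromination (N-bromosuccinimide 1.05 equiv, catalytic 2,2'-azobis(isobutyronitrile), PhCF3, 85 °C) gives 2,3,5-tribromo-4-(bromomethyl)-6-methoxyphenyl acetate F3. LiOH (3 equiv) in THF/H2O (1:3) at 0 °C → rt under high dilution, then acidification to pH 4, cleaves the aryl acetate. The phenoxide expels bromide to 3, which water captures to give 5.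

Step 1. The third bromination, at the hindered position between OMe and CH3, may overlap with ipso attack of bromine at the methyl-bearing carbon and give mixtures of 2 and side-chain bromide. The fallback sets out from 1 and comes back at 5. It removes the selectivity problem by over-brominating on purpose. Treating 1 with Br2 (4.3 equiv) in AcOH at 20 → 70 °C passes through 2, ipso-bromination at C4, loss of HBr to 3 and re-addition of HBr. This gives the Zincke pseudobromide 2,3,6-tribromo-4-hydroxy-5-methoxybenzyl bromide F1, which is filtered off. Stirring it in acetone/H2O (3:1) at rt solvolyses it by way of 3 to 5.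

**Further compounds**
F1 | step 1 | 2,3,6-tribromo-4-hydroxy-5-methoxybenzyl bromide | COc1c(O)c(Br)c(Br)c(CBr)c1Br
F2 | step 2 | 2,3,5-tribromo-6-methoxy-4-methylphenyl acetate | COc1c(OC(C)=O)c(Br)c(Br)c(C)c1Br
F3 | step 2 | 2,3,5-tribromo-4-(bromomethyl)-6-methoxyphenyl acetate | COc1c(OC(C)=O)c(Br)c(Br)c(CBr)c1Br
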